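## Retrosynthetic overview
1. Ligraminol D ⇒ remove the silyl group and trade the C9 CH2OH for an N-acyl (S)-4-benzyloxazolidinone, giving a (2S)-2-aryloxy-3-arylpropanoyl imide.
2. The C7 methylene ⇒ a benzylic C7–OH (removed by ionic deoxygenation), which reveals a syn-aldol adduct.
3. Key disconnection C7–C8: an intermolecular Evans boron aldol joins the aryloxyacetyl imide (ring B fragment) to 3,4-dimethoxybenzaldehyde (ring A fragment) and sets C8.
4. The aryloxyacetic acid ⇒ eugenol + ethyl bromoacetate (Williamson ether synthesis). The allyl group becomes 3-silyloxypropyl by hydroboration–oxidation and silylation.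
5. No ring is formed. Rings A and B are bought as veratraldehyde and eugenol, and the oxazolidinone ring is a bought, recovered auxiliary.

Assumption: the stereocentre of the given SMILES is (S) at C8 (neolignan numbering: C7 = benzylic CH2, C8 = aryloxy carbon, C9 = CH2OH carbon); TBDPS = tert-butyldiphenylsilyl.

## Route

Step 1
Reactants: 1 eugenol (4-allyl-2-methoxyphenol); 2 ethyl bromoacetate
Product: 3 ethyl 2-(4-allyl-2-methoxyphenoxy)acetate
Conditions: K2CO3 (2 equiv), acetone, reflux, 8 h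
Reagents that add atoms: none
Why: Williamson ether synthesis, in which the phenoxide formed by K2CO3 displaces the activated primary bromide of 2 by SN2 while the allyl group and the ester stay inert.

Step 2
Reactants: 3 ethyl 2-(4-allyl-2-methoxyphenoxy)acetate
Product: 5 ethyl 2-[4-(3-hydroxypropyl)-2-methoxyphenoxy]acetate, via alkylborane 4 (not isolated)
Conditions: 9-BBN (0.5 M in THF, 1.3 equiv), 0 °C to rt, 6 h; then pH 7 buffer (NaH2PO4/Na2HPO4), 30% aq H2O2, 0 °C to rt
Reagents that add atoms: 9-borabicyclo[3.3.1]nonane (9-BBN), B1C2CCCC1CCC2 (kept only in 4); hydrogen peroxide, OO (gives the hydroxyl oxygen of 5)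
Why: Brown hydroboration–oxidation, in which bulky 9-BBN adds anti-Markovnikov to the terminal alkene without reducing the ester, and oxidation at pH 7 replaces boron by hydroxyl without saponifying the activated aryloxyacetate.

Step 3
Reactants: 5 ethyl 2-[4-(3-hydroxypropyl)-2-methoxyphenoxy]acetate
Product: 6 ethyl 2-{4-[3-(tert-butyldiphenylsilyloxy)propyl]-2-methoxyphenoxy}acetate
Conditions: TBDPSCl (1.1 equiv), imidazole (2.2 equiv), DMF, 0 °C to rt
Reagents that add atoms: tert-butyl(chloro)diphenylsilane, CC(C)(C)[Si](Cl)(c1ccccc1)c1ccccc1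
Why: Imidazole-promoted silylation of the only free hydroxyl, with TBDPS chosen because it survives LiOH, Bu2BOTf, H2O2, CF3CO2H and NaBH4 in the later steps.

Step 4
Reactants: 6 ethyl 2-{4-[3-(tert-butyldiphenylsilyloxy)propyl]-2-methoxyphenoxy}acetate
Product: 8 2-{4-[3-(tert-butyldiphenylsilyloxy)propyl]-2-methoxyphenoxy}acetic acid, via lithium carboxylate 7 (not isolated)
Conditions: LiOH·H2O (2 equiv), THF/H2O 3:1, 0 °C to rt, 2 h; then 1 M HCl to pH 3, 0 °C
Reagents that add atoms: lithium hydroxide, [Li+].[OH-]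
Why: Saponification of an unhindered, activated ethyl ester is fast at room temperature, and the TBDPS ether tolerates aqueous LiOH and the brief cold acidification.

Step 5
Reactants: 8 2-{4-[3-(tert-butyldiphenylsilyloxy)propyl]-2-methoxyphenoxy}acetic acid; 9 (S)-4-benzyl-1,3-oxazolidin-2-one
Product: 11 (4S)-4-benzyl-3-(2-{4-[3-(tert-butyldiphenylsilyloxy)propyl]-2-methoxyphenoxy}acetyl)-1,3-oxazolidin-2-one, via mixed pivalic anhydride 10 (not isolated)
Conditions: PivCl (1.05 equiv), Et3N (2.5 equiv), THF, −20 °C, 1 h; then LiCl (1.1 equiv), 9 (1.0 equiv), −20 °C to rt, 12 h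
Reagents that add atoms: pivaloyl chloride, CC(C)(C)C(=O)Cl (kept only in 10)
Why: Mixed-anhydride N-acylation of the Evans auxiliary, in which LiCl/Et3N activates the oxazolidinone to attack 10 at the less hindered, more electrophilic aryloxyacetyl carbonyl and leaves the stereocentre of 9 untouched.

Step 6
Reactants: 11 (4S)-4-benzyl-3-(2-{4-[3-(tert-butyldiphenylsilyloxy)propyl]-2-methoxyphenoxy}acetyl)-1,3-oxazolidin-2-one; 12 3,4-dimethoxybenzaldehyde (veratraldehyde)
Product: 15 (4S)-4-benzyl-3-[(2S,3R)-2-{4-[3-(tert-butyldiphenylsilyloxy)propyl]-2-methoxyphenoxy}-3-(3,4-dimethoxyphenyl)-3-hydroxypropanoyl]-1,3-oxazolidin-2-one, via boron enolate 13 (not isolated), via boron aldolate 14 (not isolated)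
Conditions: Bu2BOTf (1.2 equiv), iPr2NEt (1.4 equiv), CH2Cl2, −78 to 0 °C, 45 min; 12 (1.2 equiv), −78 °C, 1 h, then 0 °C, 1 h; pH 7 buffer (NaH2PO4/Na2HPO4), MeOH, 30% H2O2, 0 °C
Reagents that add atoms: dibutylboron triflate, CCCCB(CCCC)OS(=O)(=O)C(F)(F)F (kept only in 13 and 14)
Why: Evans syn-aldol reaction, in which soft enolisation gives only the (Z)-boron enolate 13, which adds to 12 through a Zimmerman–Traxler chair with the benzyl group shielding one face, so the C7–C8 bond forms as (2S,3R) and C8 = S is the stereocentre kept in the target.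

Step 7
Reactants: 15 the (2S,3R)-syn-aldol imide
Product: 17 (4S)-4-benzyl-3-[(2S)-2-{4-[3-(tert-butyldiphenylsilyloxy)propyl]-2-methoxyphenoxy}-3-(3,4-dimethoxyphenyl)propanoyl]-1,3-oxazolidin-2-one, via benzylic cation 16 (not isolated)
Conditions: Et3SiH (5 equiv, premixed with 15), CF3CO2H (15 equiv), CH2Cl2 (0.05 M), 0 °C, 1–2 h; aq NaHCO3
Reagents that add atoms: none
Why: Ionic hydrogenation (Kursanov–Parnes type), in which CF3CO2H ionises only the 3,4-dimethoxybenzylic alcohol to the stabilised cation 16 and excess Et3SiH delivers hydride faster than H-8 is lost, so C7 becomes CH2 while C8, the imide and the TBDPS ether are untouched.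

Step 8
Reactants: 17 the (2S)-deoxygenated imide
Product: 19 (2S)-2-{4-[3-(tert-butyldiphenylsilyloxy)propyl]-2-methoxyphenoxy}-3-(3,4-dimethoxyphenyl)propan-1-ol, via aldehyde 18 (not isolated)
Conditions: NaBH4 (4 equiv), THF/H2O 4:1, 0 °C to rt, 3 h; aq NH4Cl
Reagents that add atoms: none
Why: Reductive cleavage of the N-acyloxazolidinone, in which hydride attacks the more electrophilic α-oxygenated exocyclic carbonyl, releases 9 and aldehyde 18, and reduces 18 at once, so C8 keeps its (S) configuration and the auxiliary is recovered.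

Step 9
Reactants: 19 the (2S)-mono-TBDPS ether
Product: 20 ligraminol D = (2S)-3-(3,4-dimethoxyphenyl)-2-[4-(3-hydroxypropyl)-2-methoxyphenoxy]propan-1-ol
Conditions: Bu4NF (1.0 M in THF, 1.5 equiv), THF, 0 °C to rt, 3 h
Reagents that add atoms: none
Why: Fluoride-driven desilylation (strong Si–F bond) frees the second primary alcohol without touching the aryl ethers or the stereocentre.

## Compound list
1 | eugenol (4-allyl-2-methoxyphenol) | C=CCc1ccc(O)c(OC)c1 | starting material
2 | ethyl bromoacetate | CCOC(=O)CBr | starting material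
3 | ethyl 2-(4-allyl-2-methoxyphenoxy)acetate | CCOC(=O)COc1ccc(CC=C)cc1OC | intermediate
4 | ethyl 2-{4-[3-(9-borabicyclo[3.3.1]nonan-9-yl)propyl]-2-methoxyphenoxy}acetate (alkylborane, formed in the flask) | CCOC(=O)COc1ccc(CCCB2C3CCCC2CCC3)cc1OC | intermediate
5 | ethyl 2-[4-(3-hydroxypropyl)-2-methoxyphenoxy]acetate | CCOC(=O)COc1ccc(CCCO)cc1OC | intermediate
6 | ethyl 2-{4-[3-(tert-butyldiphenylsilyloxy)propyl]-2-methoxyphenoxy}acetate | CCOC(=O)COc1ccc(CCCO[Si](c2ccccc2)(c2ccccc2)C(C)(C)C)cc1OC | intermediate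
7 | lithium 2-{4-[3-(tert-butyldiphenylsilyloxy)propyl]-2-methoxyphenoxy}acetate (formed in the flask) | [Li+].[O-]C(=O)COc1ccc(CCCO[Si](c2ccccc2)(c2ccccc2)C(C)(C)C)cc1OC | intermediate
8 | 2-{4-[3-(tert-butyldiphenylsilyloxy)propyl]-2-methoxyphenoxy}acetic acid | OC(=O)COc1ccc(CCCO[Si](c2ccccc2)(c2ccccc2)C(C)(C)C)cc1OC | intermediate
9 | (S)-4-benzyl-1,3-oxazolidin-2-one | O=C1N[C@@H](Cc2ccccc2)CO1 | starting material
10 | mixed anhydride of 8 and pivalic acid (formed in the flask) | CC(C)(C)C(=O)OC(=O)COc1ccc(CCCO[Si](c2ccccc2)(c2ccccc2)C(C)(C)C)cc1OC | intermediate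
11 | (4S)-4-benzyl-3-(2-{4-[3-(tert-butyldiphenylsilyloxy)propyl]-2-methoxyphenoxy}acetyl)-1,3-oxazolidin-2-one | O=C(COc1ccc(CCCO[Si](c2ccccc2)(c2ccccc2)C(C)(C)C)cc1OC)N1[C@@H](Cc2ccccc2)COC1=O | intermediate
12 | 3,4-dimethoxybenzaldehyde (veratraldehyde) | COc1ccc(C=O)cc1OC | starting material
13 | (Z)-dibutylboron enolate of 11 (formed in the flask) | CCCCB(CCCC)O/C(=C\Oc1ccc(CCCO[Si](c2ccccc2)(c2ccccc2)C(C)(C)C)cc1OC)N1[C@@H](Cc2ccccc2)COC1=O | intermediate
14 | O-dibutylboryl aldolate of 15, (2S,3R) (formed in the flask) | COc1ccc([C@@H](OB(CCCC)CCCC)[C@H](Oc2ccc(CCCO[Si](c3ccccc3)(c3ccccc3)C(C)(C)C)cc2OC)C(=O)N2[C@@H](Cc3ccccc3)COC2=O)cc1OC | intermediate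
15 | (4S)-4-benzyl-3-[(2S,3R)-2-{4-[3-(tert-butyldiphenylsilyloxy)propyl]-2-methoxyphenoxy}-3-(3,4-dimethoxyphenyl)-3-hydroxypropanoyl]-1,3-oxazolidin-2-one | COc1ccc([C@@H](O)[C@H](Oc2ccc(CCCO[Si](c3ccccc3)(c3ccccc3)C(C)(C)C)cc2OC)C(=O)N2[C@@H](Cc3ccccc3)COC2=O)cc1OC | intermediate
16 | 3,4-dimethoxybenzylic cation from 15 (C3 cationic, C2 still S; formed in the flask) | COc1ccc([CH+][C@H](Oc2ccc(CCCO[Si](c3ccccc3)(c3ccccc3)C(C)(C)C)cc2OC)C(=O)N2[C@@H](Cc3ccccc3)COC2=O)cc1OC | intermediate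
17 | (4S)-4-benzyl-3-[(2S)-2-{4-[3-(tert-butyldiphenylsilyloxy)propyl]-2-methoxyphenoxy}-3-(3,4-dimethoxyphenyl)propanoyl]-1,3-oxazolidin-2-one | COc1ccc(C[C@H](Oc2ccc(CCCO[Si](c3ccccc3)(c3ccccc3)C(C)(C)C)cc2OC)C(=O)N2[C@@H](Cc3ccccc3)COC2=O)cc1OC | intermediate
18 | (2S)-2-{4-[3-(tert-butyldiphenylsilyloxy)propyl]-2-methoxyphenoxy}-3-(3,4-dimethoxyphenyl)propanal (formed in the flask) | COc1ccc(C[C@H](Oc2ccc(CCCO[Si](c3ccccc3)(c3ccccc3)C(C)(C)C)cc2OC)C=O)cc1OC | intermediate
19 | (2S)-2-{4-[3-(tert-butyldiphenylsilyloxy)propyl]-2-methoxyphenoxy}-3-(3,4-dimethoxyphenyl)propan-1-ol | COc1ccc(C[C@@H](CO)Oc2ccc(CCCO[Si](c3ccccc3)(c3ccccc3)C(C)(C)C)cc2OC)cc1OC | intermediate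
20 | ligraminol D = (2S)-3-(3,4-dimethoxyphenyl)-2-[4-(3-hydroxypropyl)-2-methoxyphenoxy]propan-1-ol | COc1ccc(C[C@@H](CO)Oc2ccc(CCCO)cc2OC)cc1OC | target

## Step count and risks
Total step count: 9.
Longest linear sequence: 9 steps (1 → 20). Compounds 2, 9 and 12 enter as bought materials.

Steps most likely to fail:

1. **Step 7 (ionic deoxygenation).** Cation 16 may lose H-8 to give the α-aryloxycinnamoyl imide, or it may alkylate an electron-rich arene instead of taking up hydride. The fallback sets out from 15 and comes back at 19, bypassing steps 7 and 8. The auxiliary is removed first with NaBH4 in THF/H2O to give the (1R,2R)-1,3-diol F1. Both hydroxyls are acetylated with Ac2O/pyridine to give the (1R,2R)-diacetate F2. No acidic H-8 is left at this stage, so E1cB loss of acetate is not possible, and the blocked C7 oxygen prevents the dehydrogenative cleavage of the aryl ether. The benzylic acetate alone is then removed by catalytic hydrogenolysis (H2, 10% Pd/C, EtOH, rt) to give the (2S)-primary acetate F3. K2CO3 in MeOH takes off the remaining acetate to give 19.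

2. **Step 6 (boron aldol).** The electron-rich aldehyde 12 adds slowly, and incomplete enolisation or retro-aldol on work-up would lower yield or dr. The fallback sets out from 8 and comes back at 19, bypassing steps 5 to 8, and makes C7–C8 by Evans enolate alkylation instead. Acid 8 is joined through anhydride 10 (as in step 5) to commercial (R)-4-benzyl-1,3-oxazolidin-2-one (O=C1N[C@H](Cc2ccccc2)CO1) to give the (4R)-aryloxyacetyl imide F4. NaN(SiMe3)2 in THF at −78 °C gives the chelated sodium (Z)-enolate F5. This is alkylated with 3,4-dimethoxybenzyl bromide F6, made fresh from commercial 3,4-dimethoxybenzyl alcohol and PBr3 in Et2O at 0 °C. Attack comes from the face away from the benzyl group and gives the (4R,2S)-alkylated imide F7. The chelated enolate reacts on the opposite face to the one used in the boron aldol, so the (R)-auxiliary is needed here to reach (S)-C8. NaBH4 in THF/H2O then gives 19.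

3. **Step 8 (reductive removal of the auxiliary).** Hydride may attack the ring carbonyl and open the oxazolidinone, or aldehyde 18 may epimerise in the basic medium. The fallback sets out from 17 and comes back at 19. Hydrolysis with LiOH/H2O2 (THF/H2O, 0 °C, Na2SO3 quench), in which hydroperoxide attacks only the exocyclic carbonyl, gives the (2S)-carboxylic acid F8. BH3·THF (0 °C to rt) then reduces the acid to 19 without any free aldehyde standing in base.

## Further compounds
F1 | step 7 | (1R,2R)-2-{4-[3-(tert-butyldiphenylsilyloxy)propyl]-2-methoxyphenoxy}-1-(3,4-dimethoxyphenyl)propane-1,3-diol | COc1ccc([C@@H](O)[C@@H](CO)Oc2ccc(CCCO[Si](c3ccccc3)(c3ccccc3)C(C)(C)C)cc2OC)cc1OC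
F2 | step 7 | (1R,2R)-2-{4-[3-(tert-butyldiphenylsilyloxy)propyl]-2-methoxyphenoxy}-1-(3,4-dimethoxyphenyl)propane-1,3-diyl diacetate | COc1ccc([C@@H](OC(C)=O)[C@@H](COC(C)=O)Oc2ccc(CCCO[Si](c3ccccc3)(c3ccccc3)C(C)(C)C)cc2OC)cc1OC
F3 | step 7 | (2S)-2-{4-[3-(tert-butyldiphenylsilyloxy)propyl]-2-methoxyphenoxy}-3-(3,4-dimethoxyphenyl)propyl acetate | COc1ccc(C[C@@H](COC(C)=O)Oc2ccc(CCCO[Si](c3ccccc3)(c3ccccc3)C(C)(C)C)cc2OC)cc1OC
F4 | step 6 | (4R)-4-benzyl-3-(2-{4-[3-(tert-butyldiphenylsilyloxy)propyl]-2-methoxyphenoxy}acetyl)-1,3-oxazolidin-2-one | O=C(COc1ccc(CCCO[Si](c2ccccc2)(c2ccccc2)C(C)(C)C)cc1OC)N1[C@H](Cc2ccccc2)COC1=O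
F5 | step 6 | sodium (Z)-enolate of F4 | [Na+].[O-]/C(=C\Oc1ccc(CCCO[Si](c2ccccc2)(c2ccccc2)C(C)(C)C)cc1OC)N1[C@H](Cc2ccccc2)COC1=O
F6 | step 6 | 3,4-dimethoxybenzyl bromide | COc1ccc(CBr)cc1OC
F7 | step 6 | (4R)-4-benzyl-3-[(2S)-2-{4-[3-(tert-butyldiphenylsilyloxy)propyl]-2-methoxyphenoxy}-3-(3,4-dimethoxyphenyl)propanoyl]-1,3-oxazolidin-2-one | COc1ccc(C[C@H](Oc2ccc(CCCO[Si](c3ccccc3)(c3ccccc3)C(C)(C)C)cc2OC)C(=O)N2[C@H](Cc3ccccc3)COC2=O)cc1OC
F8 | step 8 | (2S)-2-{4-[3-(tert-butyldiphenylsilyloxy)propyl]-2-methoxyphenoxy}-3-(3,4-dimethoxyphenyl)propanoic acid | COc1ccc(C[C@H](Oc2ccc(CCCO[Si](c3ccccc3)(c3ccccc3)C(C)(C)C)cc2OC)C(=O)O)cc1OC
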